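1. Start from the amounts: the flask holds 1.30 equiv of Q against 1.00 equiv of J and as much of L, so L and J together want more Q than is there. Q is the limiting reagent.

| setting | beta | alpha | delta | flask |
|---|---|---|---|---|
| L | 0.50 M | 0.50 M | 0.25 M | 0.50 M |
| Q | 1.3 equiv | 1.3 equiv | 1.3 equiv | 1.30 equiv |
| J | 1 equiv | 1 equiv | 1 equiv | 1.00 equiv |
| X | 0.25 mol% | 0.38 mol% | 0.5 mol% | 0.5 mol% |
| remark | run made earlier | run made earlier | run made earlier |  |
| time |  |  |  | 15 d |

- beta (time / d: Z / %, L / %): 0.0833: 21.6, 75.5; 0.417: 36.1, 47.4; 2.08: 30.1, 29.3; 10.0: 27.3, 22.9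
- alpha (time / d: Z / %, L / %): 0.0833: 26.9, 69.2; 0.417: 35.4, 41.0; 2.08: 29.0, 27.0; 10.0: 26.5, 22.8
- delta (time / d: Z / %, L / %): 0.0833: 12.8, 87.1; 0.417: 25.1, 62.3; 2.08: 27.2, 41.2; 10.0: 25.1, 30.1

(readings scatter by 0.5 percentage points)

- what was read earlier has a scatter of 0.5 percentage points, one standard deviation

* the moment within 15 d at which there is most Z
* the amount of Z, in percent of the L charged, at that time

2. Which numbers must you know well? From beta at 0.25 mol% to alpha at 0.38 mol%, the highest Z reading goes from 36.1% to 35.4%, while the first Z reading moves from 21.6% to 26.9%. An error in X therefore moves the early Z reading more than the highest one. The limit of 15 d should matter little: it lies beyond the last reading at 10.0 d, and Z reads lower after 0.417 d in beta and alpha. Concentration matters: delta, charged like the flask except for its 0.25 M of L, reads 27.2% at most, and the flask stands at 0.50 M, like beta. Beta, alpha and delta share the same 1.3 equiv of Q, so they give no reading of what a different Q charge does.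

3. Now the number itself. Beta and alpha read L 22.9% and 22.8% at 10.0 d, at different loadings. Suppose Q is spent there, one Q per L lost. L lost in beta over the Q charge gives 0.593: this is the Q share, the part of the spent Q that L takes and J does not.

4. You should expect the flask to end near that L, with Z peaking near 36.1%, earlier than 0.417 d. The forecast says 37% at 0.17 d: “Z peaks near 37% at about 50% L”.

5. The flask gives 35.7% at 0.242 d.

    J + Q + X → X + D (k = 1.50 L² mol⁻² min⁻¹)
    2 X → E (k = 0.610 L mol⁻¹ min⁻¹)
    L + Q + X → X + Z (k = 3.50 L² mol⁻² min⁻¹)
    Z + X ⇌ G + X, rate k4*[X]*[Z] forward; the back reaction follows from the equilibrium constant (K = 2.00, k = 1.40 L mol⁻¹ min⁻¹)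

At 15.0 d the flask keeps 2.64% of its Q and L stands at 21.6%, so the Q share there is 0.619. In a neighbour flask charged with 0.330 equiv of Q, the share 0.593 gives L 80.4%, and that neighbour ends at L 77.4%. In the flask, Z has a half-life of 0.14 d by its forward loss to G alone, the way back uncounted and the other concentrations as charged, which is short against 15 d. At 15.0 d the flask holds G 51.5% beside Z 26.9%.

Readings and results are simulated for substances that don't exist.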